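## Retrosynthetic overview
1. Dulcisbiflavonoid A has no stereocenters. Tetra-MOM protection converts the final deprotection into a single acid step that leaves the prenyl groups intact.
2. Disconnect the C5'(left B ring)–C8'' biaryl bond by Suzuki–Miyaura coupling: a left-unit aryl-Bpin and a right-unit 8-iodoflavone.
3. Each flavone ring comes from a 2'-hydroxychalcone (Claisen–Schmidt), closed oxidatively with I2/DMSO.
4. The right-unit prenyl is placed on phloroacetophenone before the flavone forms. The left-unit prenyl is placed on commercial 4-hydroxy-3-iodobenzaldehyde, where the iodine blocks one ortho position. Iodine then goes onto the right unit at C8, the only free A-ring position.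

Assumptions:
- Unprotected polyphenols are tolerated in the Claisen–Schmidt steps (excess base).
- The tri-ortho-substituted biaryl axis is not configurationally stable, so the target is achiral as drawn.

## Route

**Step 1**
Reactants: 1 (4-hydroxy-3-iodobenzaldehyde); 2 (prenyl bromide)
Product: 3 (4-hydroxy-3-iodo-5-(3-methylbut-2-enyl)benzaldehyde)
Conditions: 2 (1.5 equiv), NaOH (2.2 equiv), H2O, 25 °C, 12 h
Reagents that add atoms: prenyl bromide, CC(C)=CCBr
Why: Phenoxide C-alkylation is favoured in water, where H-bonding shields oxygen. The only free ortho position is C5 and the para position carries CHO, so the regiochemistry is fixed. No stereocenter is formed.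

**Step 2**
Reactants: 3; 4 (2,4,6-trihydroxyacetophenone)
Product: 5 ((E)-chalcone: 1-(2,4,6-trihydroxyphenyl)-3-(4-hydroxy-3-iodo-5-prenylphenyl)prop-2-en-1-one)
Conditions: KOH (8 equiv), EtOH/H2O, 25 → 60 °C, 48 h; then HCl work-up
Reagents that add atoms: none
Why: Claisen–Schmidt condensation. Dehydration gives the thermodynamically preferred E-enone, and the aryl iodide is inert to base.

**Step 3**
Reactants: 5
Product: 6 (5,7-dihydroxy-2-(4-hydroxy-3-iodo-5-prenylphenyl)chromen-4-one)
Conditions: I2 (0.2 equiv), DMSO, 110 °C, 3 h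
Reagents that add atoms: none
Why: Oxidative cyclisation of a 2'-hydroxychalcone to a flavone (I2/DMSO). Iodine-mediated oxa-Michael addition and then oxidation give the flavone directly, with no stereocenter retained.

**Step 4**
Reactants: 6; 7 (chloromethyl methyl ether, MOMCl)
Product: 8 (7,4'-bis-MOM ether of 6; 5-OH free)
Conditions: MOMCl (2.5 equiv), K2CO3 (3 equiv), acetone, 0 → 25 °C, 6 h
Reagents that add atoms: MOMCl, ClCOC
Why: Selective O-alkylation (MOM protection). The 5-OH is H-bonded to the C4 carbonyl and unreactive, and the hindered 4'-OH is acidified by the ortho iodine.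

**Step 5**
Reactants: 8; 9 (bis(pinacolato)diboron)
Product: 10 (aryl-Bpin of 8, boron at C5', ortho to OMOM)
Conditions: 9 (1.3 equiv), PdCl2(dppf) (5 mol%), KOAc (3 equiv), dioxane, 90 °C, 6 h
Reagents that add atoms: B2pin2, CC1(C)OB(B2OC(C)(C)C(C)(C)O2)OC1(C)C
Why: Miyaura borylation of the aryl iodide. The MOM, prenyl, chromone and chelated 5-OH groups are untouched.

**Step 6**
Reactants: 4; 2
Product: 11 (2,4,6-trihydroxy-3-prenylacetophenone)
Conditions: 2 (1.0 equiv), KOH (3 equiv), H2O, 0 → 25 °C, 2 h
Reagents that add atoms: prenyl bromide, CC(C)=CCBr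
Why: Aqueous C-alkylation of the phloroglucinol-type phenoxide (Kornblum-type). The substrate is symmetric, so mono-prenylation gives a single regioisomer (moderate yield).

**Step 7**
Reactants: 11; 12 (4-hydroxybenzaldehyde)
Product: 13 ((E)-2',4,4',6'-tetrahydroxy-3'-prenylchalcone)
Conditions: KOH (10 equiv), EtOH/H2O, 25 → 60 °C, 48 h; then HCl
Reagents that add atoms: none
Why: Claisen–Schmidt condensation giving the E-enone. Any flavanone formed by oxa-Michael closure is converted to the flavone in the next step.

**Step 8**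
Reactants: 13
Product: 14 (6-prenylapigenin)
Conditions: I2 (0.2 equiv), DMSO, 110 °C, 2 h
Reagents that add atoms: none
Why: Same I2/DMSO oxidative cyclisation as Step 3. The DMSO buffers HI, which limits acid cyclisation of the prenyl group.

**Step 9**
Reactants: 14; 15 (N-iodosuccinimide)
Product: 16 (8-iodo-6-prenylapigenin)
Conditions: NIS (1.05 equiv), THF, 0 → 25 °C, 1 h, dark
Reagents that add atoms: NIS, O=C1CCC(=O)N1I
Why: Electrophilic aromatic iodination. C8 is the only free position on the phloroglucinol-type A ring and is far more nucleophilic than the trisubstituted alkene or the B ring.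

**Step 10**
Reactants: 16; 7 (MOMCl)
Product: 17 (7,4'-bis-MOM ether of 16; 5-OH free)
Conditions: MOMCl (2.5 equiv), K2CO3 (3 equiv), acetone, 0 → 25 °C, 8 h
Reagents that add atoms: MOMCl, ClCOC
Why: Same selective MOM protection as Step 4; the 5-OH stays free through chelation.

**Step 11**
Reactants: 17 (electrophile); 10 (1.5 equiv, nucleophile)
Product: 18 (tetra-MOM-protected 5'–8'' biflavone)
Conditions: Pd2(dba)3 (5 mol%), SPhos (20 mol%), K3PO4 (3 equiv), dioxane/H2O, 100 °C, 12 h
Reagents that add atoms: none
Why: Suzuki–Miyaura coupling joins C5' of the left B ring to C8'' of the right A ring. The bulky electron-rich ligand handles the tri-ortho-substituted biaryl, and no stereocenter is created.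

**Step 12**
Reactants: 18
Product: 19 (Dulcisbiflavonoid A)
Conditions: 3 M HCl, THF/MeOH (1:1), 40 °C, 6 h
Reagents that add atoms: none
Why: Acid-catalysed MOM acetal hydrolysis releases all four phenols. The prenyl groups survive at this mild acidity and temperature.

## Compound list
1 | 4-hydroxy-3-iodobenzaldehyde | O=Cc1ccc(O)c(I)c1 | starting material
2 | prenyl bromide | CC(C)=CCBr | starting material (reagent)
3 | 4-hydroxy-3-iodo-5-prenylbenzaldehyde | O=Cc1cc(I)c(O)c(CC=C(C)C)c1 | intermediate
4 | 2,4,6-trihydroxyacetophenone | CC(=O)c1c(O)cc(O)cc1O | starting material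
5 | left chalcone (E) | O=C(/C=C/c1cc(I)c(O)c(CC=C(C)C)c1)c1c(O)cc(O)cc1O | intermediate
6 | 5,7-dihydroxy-2-(4-hydroxy-3-iodo-5-prenylphenyl)chromone | CC(C)=CCc1cc(-c2cc(=O)c3c(O)cc(O)cc3o2)cc(I)c1O | intermediate
7 | chloromethyl methyl ether (MOMCl) | ClCOC | starting material (reagent)
8 | 7,4'-bis-MOM left flavone iodide | CC(C)=CCc1cc(-c2cc(=O)c3c(O)cc(OCOC)cc3o2)cc(I)c1OCOC | intermediate
9 | bis(pinacolato)diboron | CC1(C)OB(B2OC(C)(C)C(C)(C)O2)OC1(C)C | starting material (reagent)
10 | left flavone aryl-Bpin (bis-MOM) | CC(C)=CCc1cc(-c2cc(=O)c3c(O)cc(OCOC)cc3o2)cc(B2OC(C)(C)C(C)(C)O2)c1OCOC | intermediate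
11 | 2,4,6-trihydroxy-3-prenylacetophenone | CC(=O)c1c(O)cc(O)c(CC=C(C)C)c1O | intermediate
12 | 4-hydroxybenzaldehyde | O=Cc1ccc(O)cc1 | starting material
13 | right chalcone (E) | O=C(/C=C/c1ccc(O)cc1)c1c(O)cc(O)c(CC=C(C)C)c1O | intermediate
14 | 6-prenylapigenin | CC(C)=CCc1c(O)cc2oc(-c3ccc(O)cc3)cc(=O)c2c1O | intermediate
15 | N-iodosuccinimide | O=C1CCC(=O)N1I | starting material (reagent)
16 | 8-iodo-6-prenylapigenin | CC(C)=CCc1c(O)c(I)c2oc(-c3ccc(O)cc3)cc(=O)c2c1O | intermediate
17 | 7,4'-bis-MOM-8-iodo-6-prenylapigenin | CC(C)=CCc1c(OCOC)c(I)c2oc(-c3ccc(OCOC)cc3)cc(=O)c2c1O | intermediate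
18 | tetra-MOM biflavone | CC(C)=CCc1cc(-c2cc(=O)c3c(O)cc(OCOC)cc3o2)cc(-c2c(OCOC)c(CC=C(C)C)c(O)c3c(=O)cc(-c4ccc(OCOC)cc4)oc23)c1OCOC | intermediate
19 | Dulcisbiflavonoid A | CC(C)=CCc1cc(-c2cc(=O)c3c(O)cc(O)cc3o2)cc(-c2c(O)c(CC=C(C)C)c(O)c3c(=O)cc(-c4ccc(O)cc4)oc23)c1O | target (achiral; no stereocenters)

## Totals
Total steps: 12. Longest linear sequence: 7 steps (1→2→3→4→5→11→12, or 6→7→8→9→10→11→12).

## Three steps most likely to fail
1. **Step 6 (C-prenylation of phloroacetophenone; Step 1 has the same issue).** O-prenylation, di-prenylation and low yield are likely.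
   Fallback: change the approach by making the O-allyl ether, doing a thermal aromatic Claisen rearrangement to the C-allyl phenol, and converting allyl to prenyl by cross-metathesis with 2-methyl-2-butene (Grubbs II).
2. **Step 11 (hindered Suzuki coupling).** Protodeboronation or reductive deiodination may compete, and the tri-ortho-substituted biaryl is slow to form.
   Fallback: form the biaryl earlier. Couple 17 with 3-prenyl-4-(MOMO)-5-Bpin-benzaldehyde, then build the left flavone on the biaryl aldehyde by Claisen–Schmidt condensation and I2/DMSO cyclisation.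
3. **Step 8 (I2/DMSO on the prenylated chalcone; Step 3 is similar).** HI or I2 can cyclise the ortho-prenyl phenol to a chromane, or iodinate the A ring.
   Fallback: use a Baker–Venkataraman route instead. Acylate a MOM-protected 2-hydroxyacetophenone, rearrange to the 1,3-diketone, and cyclise under mild dehydrating conditions, so no iodine or HI is present.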